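**Plan**

1. Retrosynthesis cuts, in order: the four MOM ethers; the C3–C4 bond of ring C (ketone carbon to CH2), which leads back to an achiral ring A aldehyde carrying ring B as a 1-arylvinyl ether on O1; the enol ether C=C and the O1–C2 bond; on ring A the formyl C–C bond and the C6–geranyl bond.
2. Forward, ring A is elaborated from phloroglucinol (bis-MOM, O-silyl, metalation and geranylation between the two MOM ethers, desilylation, ortho-formylation). The geranylated phenol is symmetric, so the geranyl group is necessarily para to the future O1 and the formyl group ortho to it (6-geranyl, not 8-geranyl).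
3. Ring B enters as a racemic bromohydrin made from 3',4'-dihydroxyacetophenone. Mitsunobu etherification and dehydrobromination give the enol ether, ring C is closed last, and the MOM groups are then removed.
4. Enabling feature: O1 on C8a holds the enol ether CH2 (future C3) within reach of the formyl carbon (future C4) on the neighbouring ring A carbon C4a. C2 is a prochiral sp2 carbon bearing O1 and the ring B aryl with no allylic hydrogen, so one intramolecular hydroacylation makes the C3–C4 bond, ring C and the C2 stereocentre.
5. Stereochemistry: (2S) comes from catalyst control (chiral bisphosphine on rhodium) in the ring closure; the (E)-olefin of the side chain is carried unchanged from geranyl bromide.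

Key step: step 11

Assumption: the sense of induction of the bisphosphine in step 11 cannot be predicted with certainty; the enantiomer of DTBM-SEGPHOS is chosen so that the (2S)-product is favoured.

**Route**

Step 1
Reactants: 1 phloroglucinol
Product: 2 3,5-bis(methoxymethoxy)phenol
Conditions: MOMCl (2.0 equiv), iPr2NEt (2.2 equiv), DMF, 0 °C to rt; chromatography
Reagents that add atoms: chloromethyl methyl ether (MOMCl), COCCl
Why: Statistical O-alkylation (MOM acetal formation) of a symmetric triol whose three hydroxyls are equivalent, so two equivalents of MOMCl should give the bis-ether as the main component, separable from the mono- and tris-ethers.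

Step 2
Reactants: 2 3,5-bis(methoxymethoxy)phenol
Product: 3 [3,5-bis(methoxymethoxy)phenoxy]tri(propan-2-yl)silane
Conditions: TIPSCl, imidazole, DMF, rt
Reagents that add atoms: chlorotri(propan-2-yl)silane (TIPSCl), CC(C)[Si](Cl)(C(C)C)C(C)C
Why: Standard imidazole-promoted silylation of a phenol; the bulky, poorly coordinating OTIPS group removes the acidic proton and leaves the carbon between the two MOM ethers as the preferred metalation site.

Step 3
Reactants: 3 [3,5-bis(methoxymethoxy)phenoxy]tri(propan-2-yl)silane; 4 geranyl bromide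
Product: 6 {4-[(2E)-3,7-dimethylocta-2,6-dien-1-yl]-3,5-bis(methoxymethoxy)phenoxy}tri(propan-2-yl)silane, via aryllithium 5 (not isolated)
Conditions: n-BuLi, THF, 0 °C; then CuBr·SMe2 (10 mol %), 4, −78 °C to rt
Reagents that add atoms: none
Why: Directed ortho-metalation at the carbon flanked by the two chelating MOM ethers, then copper-catalysed SN2 allylation of the aryllithium by the primary allylic bromide, which should keep the (E)-olefin and, by the symmetry of 3, place the geranyl group para to the silyloxy oxygen.

Step 4
Reactants: 6 geranylated silyl ether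
Product: 7 4-[(2E)-3,7-dimethylocta-2,6-dien-1-yl]-3,5-bis(methoxymethoxy)phenol
Conditions: Bu4NF, AcOH (1:1), THF, 0 °C
Reagents that add atoms: none
Why: Fluoride-mediated desilylation of an aryl silyl ether, buffered with acetic acid so that the MOM acetals and the geranyl chain are untouched.

Step 5
Reactants: 7 4-geranyl-3,5-bis(methoxymethoxy)phenol
Product: 9 3-[(2E)-3,7-dimethylocta-2,6-dien-1-yl]-6-hydroxy-2,4-bis(methoxymethoxy)benzaldehyde, via benzylic alcohol 8 (not isolated)
Conditions: MgCl2, Et3N, paraformaldehyde, THF, reflux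
Reagents that add atoms: paraformaldehyde (as formaldehyde), C=O
Why: Casnati–Skattebøl ortho-formylation, in which the magnesium phenoxide delivers formaldehyde to the ortho carbon and a second formaldehyde oxidises the benzylic alkoxide by hydride transfer; the two ortho positions of 7 are equivalent and the para position is blocked, so only one aldehyde can form.

Step 6
Reactants: 10 1-(3,4-dihydroxyphenyl)ethan-1-one
Product: 11 1-[3,4-bis(methoxymethoxy)phenyl]ethan-1-one
Conditions: MOMCl, iPr2NEt, CH2Cl2, 0 °C to rt
Reagents that add atoms: chloromethyl methyl ether (MOMCl), COCCl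
Why: Standard MOM protection of a catechol under hindered amine base.

Step 7
Reactants: 11 1-[3,4-bis(methoxymethoxy)phenyl]ethan-1-one
Product: 14 2-bromo-1-[3,4-bis(methoxymethoxy)phenyl]ethan-1-one, via lithium enolate 12 (not isolated), via silyl enol ether 13 (not isolated)
Conditions: LiN(SiMe3)2, THF, −78 °C; Me3SiCl, −78 to 0 °C; then NBS, 0 °C
Reagents that add atoms: N-bromosuccinimide (NBS), O=C1CCC(=O)N1Br
Why: α-Bromination of a methyl ketone through its silyl enol ether with NBS, which avoids the hydrogen bromide of a direct bromination that would cleave the MOM acetals.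

Step 8
Reactants: 14 2-bromo-1-[3,4-bis(methoxymethoxy)phenyl]ethan-1-one
Product: 15 rac-2-bromo-1-[3,4-bis(methoxymethoxy)phenyl]ethan-1-ol
Conditions: NaBH4, MeOH, 0 °C; aq. NH4Cl quench
Reagents that add atoms: none
Why: Borohydride reduction of the α-bromo ketone at low temperature should stop at the bromohydrin before epoxide closure competes; the carbinol centre is left racemic because step 10 erases it.

Step 9
Reactants: 9 3-geranyl-6-hydroxy-2,4-bis(methoxymethoxy)benzaldehyde; 15 rac-2-bromo-1-[3,4-bis(methoxymethoxy)phenyl]ethan-1-ol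
Product: 16 rac-6-{2-bromo-1-[3,4-bis(methoxymethoxy)phenyl]ethoxy}-3-[(2E)-3,7-dimethylocta-2,6-dien-1-yl]-2,4-bis(methoxymethoxy)benzaldehyde
Conditions: PPh3, DIAD, THF, 0 °C to rt
Reagents that add atoms: none
Why: Mitsunobu etherification of the acidic salicylaldehyde-type phenol, the only free hydroxyl of 9, with the secondary benzylic alcohol forms the O1–C2 bond; the new centre is racemic and is removed in the next step.

Step 10
Reactants: 16 racemic bromo ether
Product: 17 6-({1-[3,4-bis(methoxymethoxy)phenyl]ethenyl}oxy)-3-[(2E)-3,7-dimethylocta-2,6-dien-1-yl]-2,4-bis(methoxymethoxy)benzaldehyde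
Conditions: KOtBu, THF, 0 °C to rt; chromatography on Et3N-deactivated silica
Reagents that add atoms: none
Why: E2 dehydrobromination, the classical route from β-bromo ethers to α-alkoxystyrenes; the only β-hydrogen is the benzylic α-aryloxy hydrogen, so only the 1-arylvinyl aryl ether can form, and the non-enolisable aldehyde should tolerate tert-butoxide at low temperature.

Step 11
Reactants: 17 enol ether aldehyde
Product: 18 (2S)-2-[3,4-bis(methoxymethoxy)phenyl]-6-[(2E)-3,7-dimethylocta-2,6-dien-1-yl]-5,7-bis(methoxymethoxy)-2,3-dihydro-4H-chromen-4-one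
Conditions: [Rh(cod)Cl]2 (2.5 mol %), DTBM-SEGPHOS (5.5 mol %) of the required handedness, Na[B(3,5-(CF3)2C6H3)4] (5 mol %), 1,4-dioxane, 4 Å MS, 60 °C
Reagents that add atoms: none
Why: Proposed new method: the cationic monovalent rhodium bisphosphine should add oxidatively into the formyl C–H bond of 17 to give an acyl hydride of trivalent rhodium (held against decarbonylation by the flanking ether oxygens), bind the enol ether, transfer hydride to its internal carbon (future C2) to give a seven-membered acyl alkyl rhodacycle, and close ring C by C–C reductive elimination between the acyl carbon and the terminal CH2, a 6-endo-trig closure overall. The closest known reaction type is the rhodium-catalysed enantioselective endo hydroacylation of 1,1-disubstituted alkenes held ortho to an aromatic aldehyde, which gives 3-substituted indan-1-ones from 2-(1-arylvinyl)benzaldehydes and 3-substituted tetralones from 2-(2-substituted allyl)benzaldehydes; here an oxygen replaces the carbon tether, a substrate class on which it has not been shown. The only new stereocentre, C2, is set in the hydride insertion, where the chiral bisphosphine decides which face of the prochiral enol ether receives the hydride (catalyst control, achiral substrate). The step needs endo over exo regioselectivity, secured because the internal carbon carries both the ring B aryl and the aryloxy oxygen, so the exo path would require a tertiary alkyl rhodium and reductive elimination to a quaternary carbon. The enol ether has no allylic hydrogen, so olefin isomerisation cannot compete, and the two trisubstituted geranyl olefins are remote and too hindered to insert. All atoms of 17 appear in 18, so the step is a catalytic isomerisation.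

Step 12
Reactants: 18 tetra-MOM flavanone
Product: 19 nymphaeol A
Conditions: HCl (1 M in MeOH), rt, argon
Reagents that add atoms: none
Why: Acid-catalysed transacetalisation of the four phenolic MOM ethers to methanol, a deprotection with precedent on prenylated polyphenols; under dilute acid at room temperature the geranyl olefins and the C2 centre should survive.

**Compound list**

1 | phloroglucinol (benzene-1,3,5-triol) | Oc1cc(O)cc(O)c1 | starting material
2 | 3,5-bis(methoxymethoxy)phenol | COCOc1cc(O)cc(OCOC)c1 | intermediate
3 | [3,5-bis(methoxymethoxy)phenoxy]tri(propan-2-yl)silane | COCOc1cc(OCOC)cc(O[Si](C(C)C)(C(C)C)C(C)C)c1 | intermediate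
4 | geranyl bromide, (2E)-1-bromo-3,7-dimethylocta-2,6-diene | CC(C)=CCC/C(C)=C/CBr | starting material
5 | {2,6-bis(methoxymethoxy)-4-[tri(propan-2-yl)silyloxy]phenyl}lithium | [Li]c1c(OCOC)cc(O[Si](C(C)C)(C(C)C)C(C)C)cc1OCOC | intermediate
6 | {4-[(2E)-3,7-dimethylocta-2,6-dien-1-yl]-3,5-bis(methoxymethoxy)phenoxy}tri(propan-2-yl)silane | CC(C)=CCC/C(C)=C/Cc1c(OCOC)cc(O[Si](C(C)C)(C(C)C)C(C)C)cc1OCOC | intermediate
7 | 4-[(2E)-3,7-dimethylocta-2,6-dien-1-yl]-3,5-bis(methoxymethoxy)phenol | CC(C)=CCC/C(C)=C/Cc1c(OCOC)cc(O)cc1OCOC | intermediate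
8 | 4-[(2E)-3,7-dimethylocta-2,6-dien-1-yl]-2-(hydroxymethyl)-3,5-bis(methoxymethoxy)phenol | CC(C)=CCC/C(C)=C/Cc1c(OCOC)cc(O)c(CO)c1OCOC | intermediate
9 | 3-[(2E)-3,7-dimethylocta-2,6-dien-1-yl]-6-hydroxy-2,4-bis(methoxymethoxy)benzaldehyde | CC(C)=CCC/C(C)=C/Cc1c(OCOC)cc(O)c(C=O)c1OCOC | intermediate
10 | 1-(3,4-dihydroxyphenyl)ethan-1-one | CC(=O)c1ccc(O)c(O)c1 | starting material
11 | 1-[3,4-bis(methoxymethoxy)phenyl]ethan-1-one | CC(=O)c1ccc(OCOC)c(OCOC)c1 | intermediate
12 | lithium 1-[3,4-bis(methoxymethoxy)phenyl]ethen-1-olate | [Li]OC(=C)c1ccc(OCOC)c(OCOC)c1 | intermediate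
13 | ({1-[3,4-bis(methoxymethoxy)phenyl]ethenyl}oxy)trimethylsilane | C=C(O[Si](C)(C)C)c1ccc(OCOC)c(OCOC)c1 | intermediate
14 | 2-bromo-1-[3,4-bis(methoxymethoxy)phenyl]ethan-1-one | O=C(CBr)c1ccc(OCOC)c(OCOC)c1 | intermediate
15 | rac-2-bromo-1-[3,4-bis(methoxymethoxy)phenyl]ethan-1-ol | OC(CBr)c1ccc(OCOC)c(OCOC)c1 | intermediate
16 | rac-6-{2-bromo-1-[3,4-bis(methoxymethoxy)phenyl]ethoxy}-3-[(2E)-3,7-dimethylocta-2,6-dien-1-yl]-2,4-bis(methoxymethoxy)benzaldehyde | CC(C)=CCC/C(C)=C/Cc1c(OCOC)cc(OC(CBr)c2ccc(OCOC)c(OCOC)c2)c(C=O)c1OCOC | intermediate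
17 | 6-({1-[3,4-bis(methoxymethoxy)phenyl]ethenyl}oxy)-3-[(2E)-3,7-dimethylocta-2,6-dien-1-yl]-2,4-bis(methoxymethoxy)benzaldehyde | CC(C)=CCC/C(C)=C/Cc1c(OCOC)cc(OC(=C)c2ccc(OCOC)c(OCOC)c2)c(C=O)c1OCOC | intermediate
18 | (2S)-2-[3,4-bis(methoxymethoxy)phenyl]-6-[(2E)-3,7-dimethylocta-2,6-dien-1-yl]-5,7-bis(methoxymethoxy)-2,3-dihydro-4H-chromen-4-one | CC(C)=CCC/C(C)=C/Cc1c(OCOC)cc2c(c1OCOC)C(=O)C[C@@H](c1ccc(OCOC)c(OCOC)c1)O2 | intermediate
19 | nymphaeol A, (2S)-2-(3,4-dihydroxyphenyl)-6-[(2E)-3,7-dimethylocta-2,6-dien-1-yl]-5,7-dihydroxy-2,3-dihydro-4H-chromen-4-one | CC(C)=CCC/C(C)=C/Cc1c(O)cc2c(c1O)C(=O)C[C@@H](c1ccc(O)c(O)c1)O2 | target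

**Summary**

Total steps: 12. Longest linear sequence: 9 steps (steps 1 to 5, then 9 to 12); the ring B branch (steps 6 to 8) joins at step 9.

**Steps most likely to fail**

Step 11 (labelled). The ring closure may lose out to exo insertion, to decarbonylation of the acyl rhodium hydride, to β-aryloxy elimination from the alkyl rhodium intermediate, to hydrolysis of the enol ether by adventitious acid, or it may proceed with poor facial selectivity. The fallback uses known chemistry and sets out from bromo ketone 14 and phenol 9. Corey–Bakshi–Shibata reduction of 14 ((S)-Me-CBS oxazaborolidine, BH3·SMe2, THF, −20 °C) should give (S)-2-bromo-1-[3,4-bis(methoxymethoxy)phenyl]ethan-1-ol F1. Mitsunobu coupling of F1 with 9 (PPh3, DIAD, toluene, −20 to 0 °C) with inversion should give the (R)-bromo ether F2, the single-enantiomer form of 16. The carbene-catalysed intramolecular acylation known for 2-(2-haloethoxy)benzaldehydes (thiazolium precatalyst, DBU, dioxane, heat), in which the Breslow intermediate displaces the primary bromide, would then form the same C3–C4 bond with the stereocentre already in place and return to the route at 18.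

Step 9. O-alkylation of the hydrogen-bonded, ortho-substituted phenol may be slow, so that ionisation or elimination of the activated electron-rich benzylic alcohol takes over. The fallback sets out from ketone 11 and phenol 9 and avoids both the Mitsunobu step and the elimination. Enolisation and triflation of 11 (KN(SiMe3)2, PhNTf2, THF, −78 °C) should give 1-[3,4-bis(methoxymethoxy)phenyl]ethenyl trifluoromethanesulfonate F3. Miyaura borylation of F3 (B2pin2, PdCl2(PPh3)2, PPh3, KOPh, toluene, 50 °C) should give 2-{1-[3,4-bis(methoxymethoxy)phenyl]ethenyl}-4,4,5,5-tetramethyl-1,3,2-dioxaborolane F4. Chan–Lam O-vinylation of 9 with F4 (Cu(OAc)2, a divalent copper salt, pyridine, 4 Å MS, CH2Cl2, air, rt) would give the enol ether directly and return to the route at 17.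

Step 12. Brønsted acid may cause cyclisation of the geranyl chain onto a flanking phenol, addition of methanol to the distal olefin, or erosion of the C2 configuration by ring opening and reclosure. The fallback sets out from 18 and replaces protic acetal solvolysis by a two-stage silyl exchange. Treatment with Me3SiOTf and 2,2'-bipyridyl (CH2Cl2, 0 °C) should convert the four aromatic MOM ethers into (2S)-6-[(2E)-3,7-dimethylocta-2,6-dien-1-yl]-5,7-bis(trimethylsilyloxy)-2-[3,4-bis(trimethylsilyloxy)phenyl]-2,3-dihydro-4H-chromen-4-one F5 without free acid. Neutral hydrolysis of F5 (water, THF, rt) would then return to the route at 19.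

**Further compounds**

F1 | step 11 | (S)-2-bromo-1-[3,4-bis(methoxymethoxy)phenyl]ethan-1-ol | O[C@H](CBr)c1ccc(OCOC)c(OCOC)c1
F2 | step 11 | 6-{(1R)-2-bromo-1-[3,4-bis(methoxymethoxy)phenyl]ethoxy}-3-[(2E)-3,7-dimethylocta-2,6-dien-1-yl]-2,4-bis(methoxymethoxy)benzaldehyde | CC(C)=CCC/C(C)=C/Cc1c(OCOC)cc(O[C@@H](CBr)c2ccc(OCOC)c(OCOC)c2)c(C=O)c1OCOC
F3 | step 9 | 1-[3,4-bis(methoxymethoxy)phenyl]ethenyl trifluoromethanesulfonate | C=C(OS(=O)(=O)C(F)(F)F)c1ccc(OCOC)c(OCOC)c1
F4 | step 9 | 2-{1-[3,4-bis(methoxymethoxy)phenyl]ethenyl}-4,4,5,5-tetramethyl-1,3,2-dioxaborolane | CC1(C)OB(C(=C)c2ccc(OCOC)c(OCOC)c2)OC1(C)C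
F5 | step 12 | (2S)-6-[(2E)-3,7-dimethylocta-2,6-dien-1-yl]-5,7-bis(trimethylsilyloxy)-2-[3,4-bis(trimethylsilyloxy)phenyl]-2,3-dihydro-4H-chromen-4-one | CC(C)=CCC/C(C)=C/Cc1c(O[Si](C)(C)C)cc2c(c1O[Si](C)(C)C)C(=O)C[C@@H](c1ccc(O[Si](C)(C)C)c(O[Si](C)(C)C)c1)O2
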